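**Retrosynthetic overview**
- Ring C (the pyranone) is the only ring that is built; it closes last by 6-endo oxa-Michael addition of a freed 2'-phenol onto a diaryl ynone (O1–C2 bond). Rings A and B are bought as benzaldehydes.
- The ynone C4–C3 bond is the key disconnection: an acyl anion equivalent (Breslow intermediate of the ring A aldehyde, NHC catalysis) is joined to the electrophilic acetylenic carbon of a ring B alkynyl(phenyl)iodonium salt.
- Ring A aldehyde: 3,4,5-trimethoxybenzaldehyde → ortho-lithiation/oxygenation → chelation-controlled 3-O-demethylation → bis-benzylation.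
- Ring B alkynyliodonium salt: 3-hydroxy-4,5-dimethoxybenzaldehyde → benzylation → Ohira–Bestmann alkyne → trivalent iodine transfer.
- Global debenzylation and ring C closure are telescoped in the final step.

Assumption: the target is a planar flavone with no stereocentre, so it is achiral and no stereocontrol is needed.

**Step 1**
Reactants: 1 3,4,5-trimethoxybenzaldehyde
Product: 5 2-hydroxy-3,4,5-trimethoxybenzaldehyde, via lithium amino alkoxide 2 (not isolated), via aryllithium 3 (not isolated), via lithium aryloxide 4 (not isolated)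
Conditions: Me2NCH2CH2N(Me)Li (1.1 equiv), THF, −20 °C; n-BuLi (2 equiv), −20 °C, 6 h; t-BuOOLi (3 equiv), −78 → 0 °C; 1 M HCl
Reagents that add atoms: tert-butyl hydroperoxide (used as its lithium salt), CC(C)(C)OO
Why: Comins-type directed ortho-metalation, in which the in situ α-amino alkoxide and the flanking 3-OMe jointly direct lithiation to C2 (C2 and C6 are equivalent by symmetry), followed by electrophilic oxygen transfer from t-BuOOLi to the aryllithium and release of the aldehyde on acidic work-up; the carbinol centre of 2–4 is racemic and disappears on work-up.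

**Step 2**
Reactants: 5 2-hydroxy-3,4,5-trimethoxybenzaldehyde
Product: 7 2,3-dihydroxy-4,5-dimethoxybenzaldehyde, via cyclic chloroborate 6 (not isolated)
Conditions: BCl3 (1.5 equiv), CH2Cl2, 0 °C → rt; H2O
Reagents that add atoms: none
Why: Chelation-controlled Lewis acid ether cleavage, in which the phenol becomes an aryloxy-BCl2 unit held by the aldehyde oxygen, boron is delivered to the adjacent 3-OMe and chloride removes its methyl group to give the five-membered catechol chloroborate, which water hydrolyses; the 4- and 5-OMe groups have no such neighbouring delivery and stay.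

**Step 3**
Reactants: 7 2,3-dihydroxy-4,5-dimethoxybenzaldehyde
Product: 8 2,3-bis(benzyloxy)-4,5-dimethoxybenzaldehyde
Conditions: BnBr (2.4 equiv), K2CO3, DMF, 60 °C, N2
Reagents that add atoms: benzyl bromide, BrCc1ccccc1
Why: Williamson ether synthesis on both phenoxides (the hydrogen-bonded 2-OH needs the warm DMF), which masks the nucleophilic oxygens that would otherwise attack the iodonium salt in step 7.

**Step 4**
Reactants: 9 3-hydroxy-4,5-dimethoxybenzaldehyde
Product: 10 3-(benzyloxy)-4,5-dimethoxybenzaldehyde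
Conditions: BnBr (1.1 equiv), K2CO3, DMF, rt
Reagents that add atoms: benzyl bromide, BrCc1ccccc1
Why: Williamson ether synthesis of the single phenol; the benzyl ether survives the basic methanol of step 5, the acidic iodine reagent of step 6 and the amine base of step 7.

**Step 5**
Reactants: 10 3-(benzyloxy)-4,5-dimethoxybenzaldehyde
Product: 11 1-(benzyloxy)-5-ethynyl-2,3-dimethoxybenzene
Conditions: MeC(O)C(N2)P(O)(OMe)2 (1.3 equiv), K2CO3 (2 equiv), MeOH, 0 °C → rt
Reagents that add atoms: dimethyl (1-diazo-2-oxopropyl)phosphonate, CC(=O)C(=[N+]=[N-])P(=O)(OC)OC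
Why: Ohira–Bestmann (Seyferth–Gilbert) homologation, in which methanolysis of the reagent gives the diazomethylphosphonate anion, Horner–Wadsworth–Emmons-type olefination gives a diazoalkene, and loss of N2 with 1,2-hydride shift gives the terminal alkyne.

**Step 6**
Reactants: 11 1-(benzyloxy)-5-ethynyl-2,3-dimethoxybenzene
Product: 12 {[3-(benzyloxy)-4,5-dimethoxyphenyl]ethynyl}(phenyl)iodonium 4-methylbenzenesulfonate
Conditions: PhI(OH)OTs (1.05 equiv), Na2SO4, CH2Cl2, rt, dark
Reagents that add atoms: [hydroxy(tosyloxy)iodo]benzene (Koser's reagent), Cc1ccc(cc1)S(=O)(=O)OI(O)c1ccccc1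
Why: Koser-type alkynyliodonium synthesis, in which the electrophilic trivalent iodine adds to the terminal alkyne and loss of the acetylenic proton with hydroxide (water is the only by-product) gives the alkynyl(phenyl)iodonium tosylate, an alkynyl cation equivalent.

**Step 7**
Reactants: 8 2,3-bis(benzyloxy)-4,5-dimethoxybenzaldehyde; 12 {[3-(benzyloxy)-4,5-dimethoxyphenyl]ethynyl}(phenyl)iodonium 4-methylbenzenesulfonate
Product: 13 1-[2,3-bis(benzyloxy)-4,5-dimethoxyphenyl]-3-[3-(benzyloxy)-4,5-dimethoxyphenyl]prop-2-yn-1-one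
Conditions: 8 (1 equiv), 12 (1.3 equiv, slow addition), 2-(pentafluorophenyl)-6,7-dihydro-5H-pyrrolo[2,1-c][1,2,4]triazol-2-ium tetrafluoroborate (20 mol%), TMEDA (1.3 equiv), toluene, −40 °C
Reagents that add atoms: none
Why: Proposed new method: the triazolylidene adds to aldehyde 8 to give a Breslow intermediate (acyl anion equivalent) whose nucleophilic carbon displaces iodobenzene from the electrophilic acetylenic carbon of 12 (direct substitution, or conjugate addition followed by 1,2-shift, both giving the same alkyne), and collapse of the adduct releases ynone 13 and the carbene; the closest known reaction type is the NHC-catalysed C–H alkynylation of heteroaryl aldehydes with alkynyl(aryl)iodonium salts under amine base at −40 °C, here extended to an electron-rich ortho-alkoxybenzaldehyde, so 12 is added slowly to keep the free carbene from being alkynylated while the slower Breslow formation catches up; no stereocentre is formed.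

**Step 8**
Reactants: 13 1-[2,3-bis(benzyloxy)-4,5-dimethoxyphenyl]-3-[3-(benzyloxy)-4,5-dimethoxyphenyl]prop-2-yn-1-one
Product: 16 8-hydroxy-2-(3-hydroxy-4,5-dimethoxyphenyl)-6,7-dimethoxy-4H-chromen-4-one (CNP0264497.0), via aryl chloroborate 14 (not isolated), via trihydroxy ynone 15 (not isolated)
Conditions: BCl3 (6 equiv), C6HMe5 (10 equiv), CH2Cl2, −78 °C; MeOH, evaporate; K2CO3 (0.5 equiv), acetone, rt, Ar
Reagents that add atoms: none
Why: Lewis acid benzyl ether cleavage at −78 °C with pentamethylbenzene as Friedel–Crafts benzyl cation trap leaves the methyl ethers intact, and after methanolysis of the borates the 2'-phenoxide closes ring C by 6-endo-dig oxa-Michael addition to the ynone (carbonate in aprotic acetone favours the flavone over the aurone); the product is achiral.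

**Compound list**
1 | 3,4,5-trimethoxybenzaldehyde | COc1cc(C=O)cc(OC)c1OC | starting material
2 | lithium {[2-(dimethylamino)ethyl](methyl)amino}(3,4,5-trimethoxyphenyl)methanolate (racemic) | [Li]OC(N(C)CCN(C)C)c1cc(OC)c(OC)c(OC)c1 | intermediate
3 | 2-lithio derivative of 2 (racemic) | [Li]OC(N(C)CCN(C)C)c1cc(OC)c(OC)c(OC)c1[Li] | intermediate
4 | dilithium 2-oxido derivative of 2 (racemic) | [Li]OC(N(C)CCN(C)C)c1cc(OC)c(OC)c(OC)c1O[Li] | intermediate
5 | 2-hydroxy-3,4,5-trimethoxybenzaldehyde | O=Cc1cc(OC)c(OC)c(OC)c1O | intermediate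
6 | 2-chloro-6,7-dimethoxy-1,3,2-benzodioxaborole-4-carbaldehyde | O=Cc1cc(OC)c(OC)c2OB(Cl)Oc12 | intermediate
7 | 2,3-dihydroxy-4,5-dimethoxybenzaldehyde | O=Cc1cc(OC)c(OC)c(O)c1O | intermediate
8 | 2,3-bis(benzyloxy)-4,5-dimethoxybenzaldehyde | O=Cc1cc(OC)c(OC)c(OCc2ccccc2)c1OCc1ccccc1 | intermediate
9 | 3-hydroxy-4,5-dimethoxybenzaldehyde | COc1cc(C=O)cc(O)c1OC | starting material
10 | 3-(benzyloxy)-4,5-dimethoxybenzaldehyde | COc1cc(C=O)cc(OCc2ccccc2)c1OC | intermediate
11 | 1-(benzyloxy)-5-ethynyl-2,3-dimethoxybenzene | COc1cc(C#C)cc(OCc2ccccc2)c1OC | intermediate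
12 | {[3-(benzyloxy)-4,5-dimethoxyphenyl]ethynyl}(phenyl)iodonium 4-methylbenzenesulfonate | COc1cc(C#C[I+]c2ccccc2)cc(OCc2ccccc2)c1OC.Cc1ccc(cc1)S(=O)(=O)[O-] | intermediate
13 | 1-[2,3-bis(benzyloxy)-4,5-dimethoxyphenyl]-3-[3-(benzyloxy)-4,5-dimethoxyphenyl]prop-2-yn-1-one | COc1cc(C#CC(=O)c2cc(OC)c(OC)c(OCc3ccccc3)c2OCc2ccccc2)cc(OCc2ccccc2)c1OC | intermediate
14 | 1-(2-chloro-6,7-dimethoxy-1,3,2-benzodioxaborol-4-yl)-3-{3-[(dichloroboranyl)oxy]-4,5-dimethoxyphenyl}prop-2-yn-1-one | COc1cc(C#CC(=O)c2cc(OC)c(OC)c3OB(Cl)Oc23)cc(OB(Cl)Cl)c1OC | intermediate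
15 | 1-(2,3-dihydroxy-4,5-dimethoxyphenyl)-3-(3-hydroxy-4,5-dimethoxyphenyl)prop-2-yn-1-one | COc1cc(C#CC(=O)c2cc(OC)c(OC)c(O)c2O)cc(O)c1OC | intermediate
16 | 8-hydroxy-2-(3-hydroxy-4,5-dimethoxyphenyl)-6,7-dimethoxy-4H-chromen-4-one | COc1cc(-c2cc(=O)c3cc(OC)c(OC)c(O)c3o2)cc(O)c1OC | target

**Step count and risks**
Total steps: 8. Longest linear sequence: 5 (steps 1, 2, 3, 7, 8; the ring B branch, steps 4, 5, 6, 7, 8, is equally long).

Most likely to fail, first: step 7. The Breslow intermediate of an electron-rich ortho-alkoxybenzaldehyde forms slowly, and the free carbene or the amine may consume the iodonium salt first. The fallback sets out from 8 and 11 and so also bypasses step 6. Alkyne 11 is deprotonated with n-BuLi in THF at −78 °C and added to aldehyde 8, giving the racemic propargylic alcohol 1-[2,3-bis(benzyloxy)-4,5-dimethoxyphenyl]-3-[3-(benzyloxy)-4,5-dimethoxyphenyl]prop-2-yn-1-ol F1. Oxidation with MnO2 in CH2Cl2 at rt comes back to the route at 13.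

Second: step 6. The trialkoxy-substituted arene of 11 may be attacked on the ring by the trivalent iodine reagent, and the product is only moderately stable. The fallback sets out from 11. It is converted with n-BuLi, then 2-isopropoxy-4,4,5,5-tetramethyl-1,3,2-dioxaborolane, then HCl in Et2O, into the alkynylboronate 2-{[3-(benzyloxy)-4,5-dimethoxyphenyl]ethynyl}-4,4,5,5-tetramethyl-1,3,2-dioxaborolane F2. Ipso boron-to-iodine exchange with PhI(OH)OTs in CH2Cl2 at rt, which is directed to the acetylenic carbon and not to the ring, comes back to the route at 12.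

Third: step 1. The doubly flanked aryllithium may be oxygenated in low yield, or lithiation may be incomplete. The fallback sets out from 1. Electrophilic bromination with NBS in MeCN gives 2-bromo-3,4,5-trimethoxybenzaldehyde F3 (both free positions are equivalent). Copper-catalysed hydroxylation of the bromide (Cu2O, 1,10-phenanthroline, KOH, DMSO/H2O, 100 °C; then HCl), assisted by the ortho aldehyde, comes back to the route at 5.

**Further compounds**
F1 | step 7 | 1-[2,3-bis(benzyloxy)-4,5-dimethoxyphenyl]-3-[3-(benzyloxy)-4,5-dimethoxyphenyl]prop-2-yn-1-ol (racemic) | COc1cc(C#CC(O)c2cc(OC)c(OC)c(OCc3ccccc3)c2OCc2ccccc2)cc(OCc2ccccc2)c1OC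
F2 | step 6 | 2-{[3-(benzyloxy)-4,5-dimethoxyphenyl]ethynyl}-4,4,5,5-tetramethyl-1,3,2-dioxaborolane | COc1cc(C#CB2OC(C)(C)C(C)(C)O2)cc(OCc2ccccc2)c1OC
F3 | step 1 | 2-bromo-3,4,5-trimethoxybenzaldehyde | COc1cc(C=O)c(Br)c(OC)c1OC
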